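**Plan**
- Labels: ring A is the central benzene, counted from the carbon that carries the one-carbon arm C7 (position 1); positions 3 and 5 carry the furan oxygens, positions 2 and 6 the furan C3 carbons, position 4 a hydrogen. Furan 1 (O–C2–C3) sits on positions 5 and 6 with the free resorcinol ring C on C3. Furan 2 (O–C2'–C3') sits on positions 3 and 2 with ring B on C3'. Ring B is counted from the carbon bonded to C3', and its position 6 is bonded to C8.
- Enabling feature: the bridge bond C7–C8 joins a carbon that can be an aldehyde on position 1 of ring A to the benzylic carbon of the 4-hydroxyphenyl group on position 6 of ring B, which can be the methide carbon of a para-quinone methide. Both carbons are electrophilic, so the aldehyde is turned into an acyl anion equivalent to join them.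
- Retrosynthetic cuts, in order: the seven ArO–CH3 bonds; the C7–O bond (C7 is a ketone before it is CH2); C7–C8 (opens the seven-membered ring); the bond from C8 to ring B; C2'–C3' and the bond from ring A to C3' (furan 2); C2–C3 and the bond from ring A to C3 (furan 1); the C–Br and benzyl–O bonds of ring A.
- Forward order: ring A dibromide, furan 1, furan 2 carrying ring B, C8 arm on ring B, seven-membered ring, C7 deoxygenation, demethylation.
- Stereochemistry: C3 and C3' come from two carbene C–H insertions under antipodal chiral dirhodium carboxylates; C2 and C2' from acid equilibration to the trans furans; C8 from the chiral triazolium carbene in the ring closure, then kept by immediate reduction and a radical (not cationic) deoxygenation.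

Key step: step 16

Assumption: the sense of induction of each chiral catalyst is taken as written; C3 and C3' are mirror-related, so the two insertions need antipodal dirhodium catalysts in any case, and either of them (or the triazolium salt of step 16) would be exchanged for its antipode if the observed sense is opposite.

Step 1
Reactants: 1 3,5-dihydroxybenzyl alcohol; 2 4-methoxybenzyl chloride (two equivalents are consumed)
Product: 3 [3,5-bis(4-methoxybenzyloxy)phenyl]methanol
Conditions: 2 (2.2 equiv), K2CO3, KI (cat.), acetone, reflux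
Reagents that add atoms: 4-methoxybenzyl chloride (second equivalent of 2), COc1ccc(CCl)cc1
Why: Twofold Williamson ether synthesis in which carbonate forms only the two phenoxides, so the benzylic alcohol stays free and the two 4-methoxybenzyl groups that later become C2 and C2' with their aryl groups are installed.

Step 2
Reactants: 3 [3,5-bis(4-methoxybenzyloxy)phenyl]methanol
Product: 4 [3,5-bis(4-methoxybenzyloxy)benzyloxy]triisopropylsilane
Conditions: TIPSCl, imidazole, DMF, rt
Reagents that add atoms: triisopropylsilyl chloride, CC(C)[Si](Cl)(C(C)C)C(C)C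
Why: Standard silylation of a primary alcohol; the bulky silyl ether should survive butyllithium (little tendency to migrate to an ortho aryllithium), hydrazine, MnO2 and CF3CO2H and offers a poorly basic oxygen to the later carbenes.

Step 3
Reactants: 4 [3,5-bis(4-methoxybenzyloxy)benzyloxy]triisopropylsilane
Product: 5 [2,6-dibromo-3,5-bis(4-methoxybenzyloxy)benzyloxy]triisopropylsilane
Conditions: NBS (2.05 equiv), MeCN, 0 °C → rt, dark
Reagents that add atoms: N-bromosuccinimide (two equivalents), O=C1CCC(=O)N1Br
Why: Electrophilic aromatic bromination should occur twice on the doubly alkoxy-activated ring A at positions 2 and 6, each para to one oxygen and ortho to the other, which react faster than position 4 between the two oxygens and than the anisole rings.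

Step 4
Reactants: 5 [2,6-dibromo-3,5-bis(4-methoxybenzyloxy)benzyloxy]triisopropylsilane; 6 3,5-dimethoxybenzonitrile
Product: 8 hydrazone of [3-bromo-4,6-bis(4-methoxybenzyloxy)-2-(triisopropylsilyloxymethyl)phenyl](3,5-dimethoxyphenyl)methanone, via NH ketimine 7 (not isolated)
Conditions: n-BuLi (1.0 equiv), THF, −78 °C; 6, −78 → 0 °C; MeOH; then N2H4·H2O, AcOH (cat.), EtOH, 80 °C
Reagents that add atoms: hydrazine (as hydrate), NN
Why: Bromine–lithium exchange of one of the two equivalent bromides, addition of the aryllithium to the nitrile and transimination of the resulting N–H ketimine with hydrazine give the hydrazone without a condensation on a di-ortho-substituted diaryl ketone.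

Step 5
Reactants: 8 hydrazone of [3-bromo-4,6-bis(4-methoxybenzyloxy)-2-(triisopropylsilyloxymethyl)phenyl](3,5-dimethoxyphenyl)methanone
Product: 10 (2S,3R)-5-bromo-3-(3,5-dimethoxyphenyl)-6-(4-methoxybenzyloxy)-2-(4-methoxyphenyl)-4-(triisopropylsilyloxymethyl)-2,3-dihydrobenzofuran (cis), via diaryldiazomethane 9 (not isolated)
Conditions: MnO2, CH2Cl2, 0 °C; filtered solution added to dirhodium tetrakis[(R)-2-(1-adamantyl)-2-phthalimidoacetate], Rh2(R-PTAD)4 (1 mol %), CH2Cl2, 0 °C → rt
Reagents that add atoms: none
Why: Hydrazone oxidation to the diaryldiazomethane followed by intramolecular 1,5-C–H insertion of the donor/donor dirhodium carbene into the benzylic ether CH2 is known to give cis-2,3-diaryl-2,3-dihydrobenzofurans, the chiral carboxylate ligands setting C3 (R) and the cis C2 being corrected in step 11.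

Step 6
Reactants: 11 3,5-dimethoxybenzaldehyde
Product: 12 2-bromo-3,5-dimethoxybenzaldehyde
Conditions: NBS, MeCN, rt
Reagents that add atoms: N-bromosuccinimide, O=C1CCC(=O)N1Br
Why: Electrophilic aromatic bromination of this aldehyde is known to go to the position ortho to the formyl group and para to a methoxy group, which places bromine on the future position 6 of ring B.

Step 7
Reactants: 10 cis-dihydrobenzofuran bromide (2S,3R); 12 2-bromo-3,5-dimethoxybenzaldehyde
Product: 13 (2-bromo-3,5-dimethoxyphenyl)[(2S,3R)-3-(3,5-dimethoxyphenyl)-6-(4-methoxybenzyloxy)-2-(4-methoxyphenyl)-4-(triisopropylsilyloxymethyl)-2,3-dihydrobenzofuran-5-yl]methanol (both carbinol epimers)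
Conditions: n-BuLi, THF, −78 °C; then 12, −78 °C; then H2O
Reagents that add atoms: none
Why: Bromine–lithium exchange and 1,2-addition of the aryllithium to the aldehyde, which is much faster at −78 °C than exchange with the aryl bromide of 12; the carbinol configuration is irrelevant because the centre is oxidised next.

Step 8
Reactants: 13 diaryl carbinol
Product: 14 (2-bromo-3,5-dimethoxyphenyl)[(2S,3R)-3-(3,5-dimethoxyphenyl)-6-(4-methoxybenzyloxy)-2-(4-methoxyphenyl)-4-(triisopropylsilyloxymethyl)-2,3-dihydrobenzofuran-5-yl]methanone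
Conditions: Dess–Martin periodinane, CH2Cl2, 0 °C → rt
Reagents that add atoms: none
Why: Dess–Martin oxidation of a secondary diaryl carbinol to the diaryl ketone under conditions that leave the silyl ether, benzyl ether and aryl bromide untouched.

Step 9
Reactants: 14 diaryl ketone
Product: 15 hydrazone of 14
Conditions: N2H4 (anhydrous), AcOH (cat.), n-BuOH, 120 °C, sealed tube
Reagents that add atoms: hydrazine, NN
Why: Acid-catalysed hydrazone condensation, driven by excess anhydrous hydrazine at high temperature because the carbonyl group carries three ortho substituents; none of the other groups reacts with hydrazine.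

Step 10
Reactants: 15 hydrazone of 14
Product: 17 cis,cis-bis(dihydrofuran) bromide (2S,3R,2'R,3'R), via diaryldiazomethane 16 (not isolated)
Conditions: MnO2, CH2Cl2, 0 °C; filtered solution added to dirhodium tetrakis[(S)-2-(1-adamantyl)-2-phthalimidoacetate], Rh2(S-PTAD)4 (1 mol %), CH2Cl2, 0 °C → rt
Reagents that add atoms: none
Why: The same hydrazone oxidation and donor/donor carbene 1,5-C–H insertion as in step 5, now into the benzyl ether on position 3 of ring A, with the antipodal catalyst so that C3' is set under catalyst control in the mirror-image sense to C3 (the distant furan 1 exerts no useful bias).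

Step 11
Reactants: 17 cis,cis-bis(dihydrofuran) bromide
Product: 18 trans,trans-bis(dihydrofuran) bromide (2R,3R,2'S,3'R)
Conditions: CF3CO2H, CH2Cl2, 0 °C → rt
Reagents that add atoms: none
Why: Acid-mediated thermodynamic epimerisation in which each C2–O bond ionises reversibly to a 4-methoxybenzyl cation held next to the phenol oxygen and recloses to the more stable trans-2,3-diaryl arrangement, C3 and C3' not being touched.

Step 12
Reactants: 18 trans,trans-bis(dihydrofuran) bromide; 19 4-(tert-butyldimethylsilyloxy)benzaldehyde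
Product: 20 diaryl carbinol at C8 (both C8 epimers)
Conditions: n-BuLi, THF, −78 °C; then 19, −78 °C; then H2O
Reagents that add atoms: none
Why: Bromine–lithium exchange at position 6 of ring B (helped by the ortho methoxy group) and 1,2-addition to the aldehyde form the bond between C8 and ring B; the C8 configuration is irrelevant because the centre becomes planar in step 16.

Step 13
Reactants: 20 diaryl carbinol at C8
Product: 21 C8 p-tolyl sulfone (both C8 epimers)
Conditions: p-TolSO2H (3 equiv), CH2Cl2, rt
Reagents that add atoms: p-toluenesulfinic acid, Cc1ccc(cc1)S(=O)O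
Why: SN1 substitution in which the doubly stabilised diarylmethyl cation formed from the carbinol under the mildly acidic conditions is captured at sulfur by the sulfinate, the aryl and alkyl silyl ethers being stable to this acid.

Step 14
Reactants: 21 C8 p-tolyl sulfone
Product: 22 diol (CH2OH on ring A and free 4-hydroxyphenyl on C8)
Conditions: Bu4NF, AcOH (1:1), THF, 0 °C → rt
Reagents that add atoms: none
Why: Fluoride cleavage of both silyl ethers, buffered with acetic acid so that the phenol stays protonated and the sulfinate is not expelled prematurely.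

Step 15
Reactants: 22 diol
Product: 23 ring A aldehyde with the 4-hydroxybenzyl p-tolyl sulfone on position 6 of ring B (2R,3R,2'S,3'S)
Conditions: MnO2 (activated, excess), CH2Cl2, rt
Reagents that add atoms: none
Why: Manganese dioxide oxidation is selective for the benzylic alcohol and should stop at the aldehyde, leaving the phenol and the sulfone untouched.

Step 16
Reactants: 23 ring A aldehyde with the 4-hydroxybenzyl p-tolyl sulfone on position 6 of ring B
Product: 25 seven-membered-ring ketone (2R,3R,2'S,3'S,8S) bearing the free 4-hydroxyphenyl group on C8, via para-quinone methide 24 (not isolated)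
Conditions: (5aS,10bR)-2-(pentafluorophenyl)-5a,10b-dihydro-4H,6H-indeno[2,1-b][1,2,4]triazolo[4,3-d][1,4]oxazinium tetrafluoroborate (20 mol %), Cs2CO3 (1.5 equiv), THF (0.01 M), 0 °C; cold pH 7 buffer work-up
Reagents that add atoms: none
Why: Proposed new method: Cs2CO3 deprotonates the phenol of 23 and expels p-toluenesulfinate to give the para-quinone methide 24, while the carbene from the triazolium salt adds to the ring A aldehyde and proton transfer gives the Breslow intermediate, whose nucleophilic carbon (C7) adds to the methide carbon (C8) in a 1,6-sense so that the phenol rearomatises and the carbene is released from the aryl ketone. The closest known reactions are carbene-catalysed intermolecular 1,6-additions of aldehydes to isolable para-quinone methides and intramolecular Stetter cyclisations, together with carbene catalysis run in the presence of quinone methides generated in the flask. The seven-membered ring closes in the 7-exo-trig mode, the methide C=C bond lying outside the new ring. C8 is set by the chiral carbene, which selects the methide face, reinforced by the substrate in which C2' of furan 2 shields one face, so that the 4-hydroxyphenyl group ends anti to C2' (8S, C8–H trans to C3'–H). The step needs C-acylation within the molecule to outrun sulfinate return (reversible), benzoin coupling, O-acylation and oligomerisation of 24; the aldehyde without alpha-hydrogen and with two ortho substituents (no self-coupling, yet still reached by the small N-C6F5 carbene), high dilution, the low stationary concentration of 24 and the irreversible rearomatisation are what secure it. The C8–H next to the new ketone is acidic, hence the limited base, low temperature, neutral work-up and direct use in step 17.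

Step 17
Reactants: 25 seven-membered-ring ketone
Product: 26 C7 alcohol (either C7 epimer; 8S retained)
Conditions: NaBH4, CeCl3·7H2O, MeOH/THF, −20 → 0 °C
Reagents that add atoms: none
Why: Luche reduction delivers hydride to the hindered aryl ketone under weakly basic conditions that should not enolise C8, and the new C7 carbinol configuration is irrelevant because the oxygen is removed in step 20.

Step 18
Reactants: 26 C7 alcohol
Product: 27 C7 alcohol with the C8 aryl group as its methyl ether
Conditions: MeI, K2CO3, acetone, rt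
Reagents that add atoms: iodomethane, CI
Why: Williamson methylation in which carbonate deprotonates only the phenol, so the hindered secondary alcohol stays free; C8–H is no longer acidic once the ketone is reduced.

Step 19
Reactants: 27 C7 alcohol with the C8 aryl group as its methyl ether
Product: 28 O-(C7) S-methyl xanthate
Conditions: NaH, THF, 0 °C; CS2; then MeI, rt
Reagents that add atoms: carbon disulfide, S=C=S; iodomethane, CI
Why: Xanthate formation (alkoxide addition to CS2, then S-methylation) uses the smallest available thiocarbonyl electrophile and so suits a secondary alcohol flanked on both sides.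

Step 20
Reactants: 28 O-(C7) S-methyl xanthate
Product: 29 heptamethyl ether of the target (C7 = CH2)
Conditions: Bu3SnH, Et3B, air, toluene, rt
Reagents that add atoms: none
Why: Barton–McCombie deoxygenation through the C7 benzylic radical, chosen over ionic hydrogenation because a C7 cation would invite hydride or aryl shift from C8 and loss of its configuration; room-temperature initiation avoids Chugaev elimination.

Step 21
Reactants: 29 heptamethyl ether of the target
Product: 30 target CNP0136963.1 (2R,3R,2'S,3'S,8S)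
Conditions: BBr3, CH2Cl2, −78 °C → rt; then H2O
Reagents that add atoms: none
Why: Lewis acid cleavage of the seven aryl methyl ethers; any reversible ionisation at C2 or C2' returns the trans furans, which are the thermodynamic isomers, and C3, C3' and C8 carry no leaving group.

**Compound list**
1 | 3,5-dihydroxybenzyl alcohol | OCc1cc(O)cc(O)c1 | starting material
2 | 4-methoxybenzyl chloride | COc1ccc(CCl)cc1 | starting material
3 | [3,5-bis(4-methoxybenzyloxy)phenyl]methanol | OCc1cc(OCc2ccc(OC)cc2)cc(OCc2ccc(OC)cc2)c1 | intermediate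
4 | [3,5-bis(4-methoxybenzyloxy)benzyloxy]triisopropylsilane | CC(C)[Si](OCc1cc(OCc2ccc(OC)cc2)cc(OCc2ccc(OC)cc2)c1)(C(C)C)C(C)C | intermediate
5 | [2,6-dibromo-3,5-bis(4-methoxybenzyloxy)benzyloxy]triisopropylsilane | CC(C)[Si](OCc1c(Br)c(OCc2ccc(OC)cc2)cc(OCc2ccc(OC)cc2)c1Br)(C(C)C)C(C)C | intermediate
6 | 3,5-dimethoxybenzonitrile | COc1cc(OC)cc(C#N)c1 | starting material
7 | [3-bromo-4,6-bis(4-methoxybenzyloxy)-2-(triisopropylsilyloxymethyl)phenyl](3,5-dimethoxyphenyl)methanimine (NH ketimine, formed in the flask) | CC(C)[Si](OCc1c(Br)c(OCc2ccc(OC)cc2)cc(OCc2ccc(OC)cc2)c1C(=N)c1cc(OC)cc(OC)c1)(C(C)C)C(C)C | intermediate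
8 | hydrazone of [3-bromo-4,6-bis(4-methoxybenzyloxy)-2-(triisopropylsilyloxymethyl)phenyl](3,5-dimethoxyphenyl)methanone | CC(C)[Si](OCc1c(Br)c(OCc2ccc(OC)cc2)cc(OCc2ccc(OC)cc2)c1C(=NN)c1cc(OC)cc(OC)c1)(C(C)C)C(C)C | intermediate
9 | [3-bromo-4,6-bis(4-methoxybenzyloxy)-2-(triisopropylsilyloxymethyl)phenyl](3,5-dimethoxyphenyl)diazomethane (formed in the flask) | CC(C)[Si](OCc1c(Br)c(OCc2ccc(OC)cc2)cc(OCc2ccc(OC)cc2)c1C(=[N+]=[N-])c1cc(OC)cc(OC)c1)(C(C)C)C(C)C | intermediate
10 | (2S,3R)-5-bromo-3-(3,5-dimethoxyphenyl)-6-(4-methoxybenzyloxy)-2-(4-methoxyphenyl)-4-(triisopropylsilyloxymethyl)-2,3-dihydrobenzofuran (cis furan 1) | CC(C)[Si](OCc1c(Br)c(OCc2ccc(OC)cc2)cc2c1[C@@H](c1cc(OC)cc(OC)c1)[C@@H](c1ccc(OC)cc1)O2)(C(C)C)C(C)C | intermediate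
11 | 3,5-dimethoxybenzaldehyde | COc1cc(C=O)cc(OC)c1 | starting material
12 | 2-bromo-3,5-dimethoxybenzaldehyde | COc1cc(C=O)c(Br)c(OC)c1 | intermediate
13 | (2-bromo-3,5-dimethoxyphenyl)[(2S,3R)-3-(3,5-dimethoxyphenyl)-6-(4-methoxybenzyloxy)-2-(4-methoxyphenyl)-4-(triisopropylsilyloxymethyl)-2,3-dihydrobenzofuran-5-yl]methanol (both carbinol epimers) | CC(C)[Si](OCc1c(C(O)c2cc(OC)cc(OC)c2Br)c(OCc2ccc(OC)cc2)cc2c1[C@@H](c1cc(OC)cc(OC)c1)[C@@H](c1ccc(OC)cc1)O2)(C(C)C)C(C)C | intermediate
14 | (2-bromo-3,5-dimethoxyphenyl)[(2S,3R)-3-(3,5-dimethoxyphenyl)-6-(4-methoxybenzyloxy)-2-(4-methoxyphenyl)-4-(triisopropylsilyloxymethyl)-2,3-dihydrobenzofuran-5-yl]methanone | CC(C)[Si](OCc1c(C(=O)c2cc(OC)cc(OC)c2Br)c(OCc2ccc(OC)cc2)cc2c1[C@@H](c1cc(OC)cc(OC)c1)[C@@H](c1ccc(OC)cc1)O2)(C(C)C)C(C)C | intermediate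
15 | hydrazone of 14 | CC(C)[Si](OCc1c(C(=NN)c2cc(OC)cc(OC)c2Br)c(OCc2ccc(OC)cc2)cc2c1[C@@H](c1cc(OC)cc(OC)c1)[C@@H](c1ccc(OC)cc1)O2)(C(C)C)C(C)C | intermediate
16 | diaryldiazomethane from 15 (C=N2 in place of C=N–NH2, formed in the flask) | CC(C)[Si](OCc1c(C(=[N+]=[N-])c2cc(OC)cc(OC)c2Br)c(OCc2ccc(OC)cc2)cc2c1[C@@H](c1cc(OC)cc(OC)c1)[C@@H](c1ccc(OC)cc1)O2)(C(C)C)C(C)C | intermediate
17 | cis,cis-bis(dihydrofuran) bromide: ring A fused to furan 1 (2S,3R; 4-methoxyphenyl on C2, 3,5-dimethoxyphenyl on C3) and furan 2 (2'R,3'R; 4-methoxyphenyl on C2', 2-bromo-3,5-dimethoxyphenyl = ring B on C3'); CH2OSi(i-Pr)3 on position 1 of ring A | CC(C)[Si](OCc1c2c(cc3c1[C@@H](c1cc(OC)cc(OC)c1)[C@@H](c1ccc(OC)cc1)O3)O[C@@H](c1ccc(OC)cc1)[C@H]2c1cc(OC)cc(OC)c1Br)(C(C)C)C(C)C | intermediate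
18 | trans,trans isomer of 17 (2R,3R,2'S,3'R; the descriptor 3'R arises only because bromine ranks ring B above ring A, the arrangement at C3' is that of the target) | CC(C)[Si](OCc1c2c(cc3c1[C@@H](c1cc(OC)cc(OC)c1)[C@H](c1ccc(OC)cc1)O3)O[C@H](c1ccc(OC)cc1)[C@H]2c1cc(OC)cc(OC)c1Br)(C(C)C)C(C)C | intermediate
19 | 4-(tert-butyldimethylsilyloxy)benzaldehyde | CC(C)(C)[Si](C)(C)Oc1ccc(C=O)cc1 | starting material
20 | diaryl carbinol: 18 with the bromine of ring B replaced by CH(OH)(4-tert-butyldimethylsilyloxyphenyl) (C8, both epimers; 2R,3R,2'S,3'S) | CC(C)[Si](OCc1c2c(cc3c1[C@@H](c1cc(OC)cc(OC)c1)[C@H](c1ccc(OC)cc1)O3)O[C@H](c1ccc(OC)cc1)[C@H]2c1cc(OC)cc(OC)c1C(O)c1ccc(O[Si](C)(C)C(C)(C)C)cc1)(C(C)C)C(C)C | intermediate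
21 | sulfone: 20 with the C8 hydroxyl replaced by p-tolylsulfonyl (both C8 epimers) | CC(C)[Si](OCc1c2c(cc3c1[C@@H](c1cc(OC)cc(OC)c1)[C@H](c1ccc(OC)cc1)O3)O[C@H](c1ccc(OC)cc1)[C@H]2c1cc(OC)cc(OC)c1C(c1ccc(O[Si](C)(C)C(C)(C)C)cc1)S(=O)(=O)c1ccc(C)cc1)(C(C)C)C(C)C | intermediate
22 | diol: 21 without the two silyl groups (CH2OH on ring A, free 4-hydroxyphenyl on C8) | OCc1c2c(cc3c1[C@@H](c1cc(OC)cc(OC)c1)[C@H](c1ccc(OC)cc1)O3)O[C@H](c1ccc(OC)cc1)[C@H]2c1cc(OC)cc(OC)c1C(c1ccc(O)cc1)S(=O)(=O)c1ccc(C)cc1 | intermediate
23 | ring A aldehyde (CHO on position 1) with both trans dihydrofurans and the (4-hydroxyphenyl)(p-tolylsulfonyl)methyl group on position 6 of ring B (2R,3R,2'S,3'S; both C8 epimers) | O=Cc1c2c(cc3c1[C@@H](c1cc(OC)cc(OC)c1)[C@H](c1ccc(OC)cc1)O3)O[C@H](c1ccc(OC)cc1)[C@H]2c1cc(OC)cc(OC)c1C(c1ccc(O)cc1)S(=O)(=O)c1ccc(C)cc1 | intermediate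
24 | para-quinone methide: 23 after loss of p-toluenesulfinic acid, ring B–CH=(4-oxocyclohexa-2,5-dien-1-ylidene) (formed in the flask) | O=Cc1c2c(cc3c1[C@@H](c1cc(OC)cc(OC)c1)[C@H](c1ccc(OC)cc1)O3)O[C@H](c1ccc(OC)cc1)[C@H]2c1cc(OC)cc(OC)c1C=C1C=CC(=O)C=C1 | intermediate
25 | seven-membered-ring ketone: C7(=O) joins position 1 of ring A to C8; C8 (S) bears H and 4-hydroxyphenyl and is bonded to position 6 of ring B (2R,3R,2'S,3'S,8S) | Oc1ccc([C@@H]2C(=O)c3c4c(cc5c3[C@@H](c3cc(OC)cc(OC)c3)[C@H](c3ccc(OC)cc3)O5)O[C@H](c3ccc(OC)cc3)[C@H]4c3cc(OC)cc(OC)c32)cc1 | intermediate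
26 | C7 alcohol: 25 reduced at C7 (either C7 epimer) | Oc1ccc([C@@H]2C(O)c3c4c(cc5c3[C@@H](c3cc(OC)cc(OC)c3)[C@H](c3ccc(OC)cc3)O5)O[C@H](c3ccc(OC)cc3)[C@H]4c3cc(OC)cc(OC)c32)cc1 | intermediate
27 | 26 with the C8 aryl group as 4-methoxyphenyl | COc1ccc([C@@H]2C(O)c3c4c(cc5c3[C@@H](c3cc(OC)cc(OC)c3)[C@H](c3ccc(OC)cc3)O5)O[C@H](c3ccc(OC)cc3)[C@H]4c3cc(OC)cc(OC)c32)cc1 | intermediate
28 | O-(C7) S-methyl xanthate of 27 | COc1ccc([C@@H]2C(OC(=S)SC)c3c4c(cc5c3[C@@H](c3cc(OC)cc(OC)c3)[C@H](c3ccc(OC)cc3)O5)O[C@H](c3ccc(OC)cc3)[C@H]4c3cc(OC)cc(OC)c32)cc1 | intermediate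
29 | heptamethyl ether of the target (C7 = CH2; 2R,3R,2'S,3'S,8S) | COc1ccc([C@@H]2Cc3c4c(cc5c3[C@@H](c3cc(OC)cc(OC)c3)[C@H](c3ccc(OC)cc3)O5)O[C@H](c3ccc(OC)cc3)[C@H]4c3cc(OC)cc(OC)c32)cc1 | intermediate
30 | CNP0136963.1 (2R,3R,2'S,3'S,8S) | Oc1ccc([C@@H]2Cc3c4c(cc5c3[C@@H](c3cc(O)cc(O)c3)[C@H](c3ccc(O)cc3)O5)O[C@H](c3ccc(O)cc3)[C@H]4c3cc(O)cc(O)c32)cc1 | target

**Count and risks**
Total step count: 21. Longest linear sequence: 20 steps (steps 1–5 and 7–21; step 6 is a one-step branch).

Steps most likely to fail:

Step 16. The flanked aldehyde may form the Breslow intermediate too slowly, so that the quinone methide is lost to oligomerisation, sulfinate return or O-acylation of the phenoxide; the face selectivity at C8 may also be poor. Fallback (sets out from 18, returns at 27): the same ring is closed from the other side by palladium-catalysed intramolecular alpha-arylation of a ketone. Bu4NF in THF removes the silyl group of 18 to give the primary alcohol F1. Dess–Martin periodinane gives the aldehyde F2. 4-Methoxybenzylmagnesium chloride (THF, 0 °C) adds to give the secondary alcohol F3, and a second Dess–Martin oxidation gives the aryl benzyl ketone F4. Pd2(dba)3, 2-dicyclohexylphosphino-2',4',6'-triisopropylbiphenyl and NaOt-Bu in toluene at 80 °C should join the enolate carbon to position 6 of ring B in place of bromine and give the seven-membered-ring ketone F5, the O-methyl ether of 25. Its C8 is expected to equilibrate under the base to the configuration with the aryl group anti to C2'. NaBH4/CeCl3·7H2O reduction of F5 gives 27.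

Step 9. The condensation may stall because three ortho substituents shield both faces of the carbonyl group, or azine formation may take over. Fallback (sets out from 10 and 12, returns at 15): the C=N bond is made from a nitrile, so no carbonyl condensation is needed. Aldehyde 12 is converted with I2 and aqueous NH3 in THF into 2-bromo-3,5-dimethoxybenzonitrile F6. Bromide 10 is lithiated (n-BuLi, THF, −78 °C) and transmetalated with MgBr2·OEt2. The arylmagnesium bromide is added to F6 with CuBr (cat.) in THF at reflux; magnesium is used instead of lithium to avoid bromine–metal exchange with F6. Methanol quench gives the NH ketimine F7. Transimination of F7 with N2H4·H2O and AcOH in EtOH gives hydrazone 15.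

Step 10. The crowded diaryl carbene may be diverted (oxonium ylide formation at the silyl ether oxygen, azine formation) or may insert with low facial selectivity. Fallback (sets out from 14, returns at 18): furan 2 is closed by an anionic cyclisation and ionic hydrogenation, without a diazo compound. Lithium 2,2,6,6-tetramethylpiperidide (THF, −78 → 0 °C) deprotonates the 4-methoxybenzyl ether CH2 of 14, and the carbanion adds to the neighbouring ketone to give the 3'-hydroxy-dihydrofuran F8 (mixture at C2' and C3'). Et3SiH and CF3CO2H in CH2Cl2 reduce the tertiary benzylic alcohol through the C3' cation and equilibrate both furans to trans. C3' is not controlled by the distant furan 1, so 18 would be separated by chromatography from its diastereomer F9, which has the opposite configuration at C2' and C3'.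

Further compounds
F1 | step 16 | primary alcohol: 18 with CH2OH on ring A in place of the silyl ether | OCc1c2c(cc3c1[C@@H](c1cc(OC)cc(OC)c1)[C@H](c1ccc(OC)cc1)O3)O[C@H](c1ccc(OC)cc1)[C@H]2c1cc(OC)cc(OC)c1Br
F2 | step 16 | aldehyde: CHO on ring A, bromine still on ring B | O=Cc1c2c(cc3c1[C@@H](c1cc(OC)cc(OC)c1)[C@H](c1ccc(OC)cc1)O3)O[C@H](c1ccc(OC)cc1)[C@H]2c1cc(OC)cc(OC)c1Br
F3 | step 16 | secondary alcohol: ring A–CH(OH)CH2(4-methoxyphenyl) (both carbinol epimers) | COc1ccc(CC(O)c2c3c(cc4c2[C@@H](c2cc(OC)cc(OC)c2)[C@H](c2ccc(OC)cc2)O4)O[C@H](c2ccc(OC)cc2)[C@H]3c2cc(OC)cc(OC)c2Br)cc1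
F4 | step 16 | aryl benzyl ketone: ring A–C(=O)CH2(4-methoxyphenyl) | COc1ccc(CC(=O)c2c3c(cc4c2[C@@H](c2cc(OC)cc(OC)c2)[C@H](c2ccc(OC)cc2)O4)O[C@H](c2ccc(OC)cc2)[C@H]3c2cc(OC)cc(OC)c2Br)cc1
F5 | step 16 | seven-membered-ring ketone with 4-methoxyphenyl on C8 (O-methyl ether of 25; 8S) | COc1ccc([C@@H]2C(=O)c3c4c(cc5c3[C@@H](c3cc(OC)cc(OC)c3)[C@H](c3ccc(OC)cc3)O5)O[C@H](c3ccc(OC)cc3)[C@H]4c3cc(OC)cc(OC)c32)cc1
F6 | step 9 | 2-bromo-3,5-dimethoxybenzonitrile | COc1cc(C#N)c(Br)c(OC)c1
F7 | step 9 | NH ketimine corresponding to ketone 14 (C=NH in place of C=O) | CC(C)[Si](OCc1c(C(=N)c2cc(OC)cc(OC)c2Br)c(OCc2ccc(OC)cc2)cc2c1[C@@H](c1cc(OC)cc(OC)c1)[C@@H](c1ccc(OC)cc1)O2)(C(C)C)C(C)C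
F8 | step 10 | 3'-hydroxy-dihydrofuran from cyclisation of 14 (furan 1 cis 2S,3R; C2' and C3' as mixture) | CC(C)[Si](OCc1c2c(cc3c1[C@@H](c1cc(OC)cc(OC)c1)[C@@H](c1ccc(OC)cc1)O3)OC(c1ccc(OC)cc1)C2(O)c1cc(OC)cc(OC)c1Br)(C(C)C)C(C)C
F9 | step 10 | diastereomer of 18 with furan 2 of opposite configuration (2R,3R,2'R,3'S) | CC(C)[Si](OCc1c2c(cc3c1[C@@H](c1cc(OC)cc(OC)c1)[C@H](c1ccc(OC)cc1)O3)O[C@@H](c1ccc(OC)cc1)[C@@H]2c1cc(OC)cc(OC)c1Br)(C(C)C)C(C)C
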